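**Assumption:** the target has no stereocentre and no stereogenic double bond, so it is achiral; the given SMILES is the only form and no stereocontrol is needed.

## Retrosynthetic overview

1. Dioxepinone (depsidone lactone) ring, formed last: carbodiimide lactonisation of a diaryl ether hydroxy acid; only the ring B hydroxyl ortho to the ether oxygen can reach the carboxyl.
2. Diaryl ether C–O bond: Ullmann coupling of a ring B phenol with a ring A ortho-bromo salicylic acid.
3. Ring A: 5-bromoresorcinol plus prenal gives the 2,2-dimethylpyran ring (formed first), then ortho-carboxylation.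
4. Ring B: methoxyhydroquinone, bis-MOM protection, ortho-lithiation/prenylation between OMe and OMOM, para-bromination, hydroxylation.
5. Ring order: pyran ring (step 5), then the seven-membered lactone (step 9); both benzene rings are bought in.

## Route

Step 1
Reactants: 1 2-methoxybenzene-1,4-diol (methoxyhydroquinone)
Product: 2 2-methoxy-1,4-bis(methoxymethoxy)benzene
Conditions: NaH (2.5 equiv), MOMCl (2.4 equiv), DMF, 0 °C to rt
Reagents that add atoms: chloromethyl methyl ether, MOMCl (COCCl)
Why: Williamson-type O-alkylation of both phenoxides gives the bis-MOM ether, which protects the hydroquinone oxygens and makes them ortho-directing groups.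

Step 2
Reactants: 2 2-methoxy-1,4-bis(methoxymethoxy)benzene; 3 1-bromo-3-methylbut-2-ene (prenyl bromide)
Product: 5 2-methoxy-1,4-bis(methoxymethoxy)-3-(3-methylbut-2-en-1-yl)benzene, via aryllithium 4 (not isolated)
Conditions: n-BuLi (1.2 equiv), TMEDA, THF, 0 °C, 1 h; then CuBr·SMe2 (10 mol%), 3, −78 °C to rt
Reagents that add atoms: none
Why: Directed ortho-metalation takes the one C–H flanked by OMe and OMOM (cooperative 1,3-directing groups), and the aryllithium is alkylated at the primary carbon of prenyl bromide in a copper-catalysed SN2 coupling.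

Step 3
Reactants: 5 2-methoxy-1,4-bis(methoxymethoxy)-3-(3-methylbut-2-en-1-yl)benzene
Product: 6 1-bromo-4-methoxy-2,5-bis(methoxymethoxy)-3-(3-methylbut-2-en-1-yl)benzene
Conditions: NBS (1.05 equiv), dry MeCN, −20 to 0 °C, dark
Reagents that add atoms: N-bromosuccinimide, NBS (O=C1CCC(=O)N1Br)
Why: Electrophilic aromatic bromination goes para to the methoxy group (activated by para-OMe and ortho-OMOM) and on this very electron-rich arene should outrun attack of NBS on the isolated alkene in dry, cold MeCN.

Step 4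
Reactants: 6 1-bromo-4-methoxy-2,5-bis(methoxymethoxy)-3-(3-methylbut-2-en-1-yl)benzene
Product: 7 4-methoxy-2,5-bis(methoxymethoxy)-3-(3-methylbut-2-en-1-yl)phenol
Conditions: Pd2(dba)3 (2 mol%), tBuXPhos (8 mol%), KOH (3 equiv), 1,4-dioxane/H2O 1:1, 100 °C, Ar; then aq. NH4Cl
Reagents that add atoms: potassium hydroxide ([K+].[OH-])
Why: Palladium-catalysed C–O coupling of the aryl bromide with hydroxide (Buchwald-type hydroxylation) gives the phenol without touching the base-stable MOM ethers or the prenyl group.

Step 5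
Reactants: 8 5-bromobenzene-1,3-diol (5-bromoresorcinol); 9 3-methylbut-2-enal (prenal)
Product: 11 7-bromo-2,2-dimethyl-2H-chromen-5-ol, via ortho-quinone methide 10 (not isolated)
Conditions: ethylenediammonium diacetate (10 mol%), toluene, reflux, Dean–Stark; 8 in slight excess
Reagents that add atoms: none
Why: Amine-salt-catalysed Knoevenagel-type condensation at C2 of the resorcinol (between the two hydroxyls, the site not flanked by bromine, as with orcinol and olivetol) gives an ortho-quinone methide that closes by oxa-6π electrocyclisation to the 2,2-dimethylchromene.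

Step 6
Reactants: 11 7-bromo-2,2-dimethyl-2H-chromen-5-ol
Product: 13 7-bromo-5-hydroxy-2,2-dimethyl-2H-chromene-6-carboxylic acid, via magnesium salicylate chelate 12 (not isolated)
Conditions: MeOMgOCO2Me (2 M in DMF, 8 equiv), 120 °C, Ar; then cold 1 M HCl
Reagents that add atoms: methyl magnesium carbonate, MeOMgOCO2Me (COC(=O)O[Mg]OC)
Why: Magnesium-templated ortho-carboxylation (Kolbe–Schmitt-type reaction with Stiles' reagent, as in the carboxylation of cannabinoid phenols) can only go to the single free position ortho to the phenol, and the chelated magnesium salicylate drives the equilibrium.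

Step 7
Reactants: 13 7-bromo-5-hydroxy-2,2-dimethyl-2H-chromene-6-carboxylic acid; 7 4-methoxy-2,5-bis(methoxymethoxy)-3-(3-methylbut-2-en-1-yl)phenol
Product: 14 5-hydroxy-7-[4-methoxy-2,5-bis(methoxymethoxy)-3-(3-methylbut-2-en-1-yl)phenoxy]-2,2-dimethyl-2H-chromene-6-carboxylic acid
Conditions: CuI (20 mol%), N,N-dimethylglycine (40 mol%), Cs2CO3 (3.5 equiv), DMF, 90 °C, Ar; then cold aq. citric acid
Reagents that add atoms: none
Why: Carboxylate-assisted Ullmann diaryl ether synthesis (Hurtley-type activation of the ortho-bromobenzoate) joins the only free phenol oxygen of ring B to C7 of ring A, while the MOM ethers keep the other two ring B oxygens out of the coupling.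

Step 8
Reactants: 14 5-hydroxy-7-[4-methoxy-2,5-bis(methoxymethoxy)-3-(3-methylbut-2-en-1-yl)phenoxy]-2,2-dimethyl-2H-chromene-6-carboxylic acid
Product: 15 7-[2,5-dihydroxy-4-methoxy-3-(3-methylbut-2-en-1-yl)phenoxy]-5-hydroxy-2,2-dimethyl-2H-chromene-6-carboxylic acid
Conditions: HCl (about 1 M in MeOH), THF, 0 °C to rt, Ar, dark; concentrate cold and use crude
Reagents that add atoms: none
Why: Acid-catalysed acetal exchange with methanol removes both MOM groups as dimethoxymethane under conditions cold and dilute enough to spare the prenyl group, the chromene and the electron-rich salicylic acid.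

Step 9
Reactants: 15 7-[2,5-dihydroxy-4-methoxy-3-(3-methylbut-2-en-1-yl)phenoxy]-5-hydroxy-2,2-dimethyl-2H-chromene-6-carboxylic acid
Product: 17 garcinisidone B, via O-acylisourea 16 (not isolated)
Conditions: DCC (1.1 equiv), THF (0.005 M), 0 °C to rt, Ar
Reagents that add atoms: none
Why: Carbodiimide-mediated lactonisation closes the seven-membered depsidone ring because only the hydroxyl ortho to the diaryl ether oxygen can reach the activated carboxyl, so the para-related hydroxyl stays free.

## Compound list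

1 | 2-methoxybenzene-1,4-diol | COc1cc(O)ccc1O | starting material
2 | 2-methoxy-1,4-bis(methoxymethoxy)benzene | COCOc1ccc(OCOC)c(OC)c1 | intermediate
3 | 1-bromo-3-methylbut-2-ene | CC(C)=CCBr | starting material
4 | [2-methoxy-3,6-bis(methoxymethoxy)phenyl]lithium | [Li]c1c(OC)c(OCOC)ccc1OCOC | intermediate
5 | 2-methoxy-1,4-bis(methoxymethoxy)-3-(3-methylbut-2-en-1-yl)benzene | COCOc1ccc(OCOC)c(OC)c1CC=C(C)C | intermediate
6 | 1-bromo-4-methoxy-2,5-bis(methoxymethoxy)-3-(3-methylbut-2-en-1-yl)benzene | COCOc1c(Br)cc(OCOC)c(OC)c1CC=C(C)C | intermediate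
7 | 4-methoxy-2,5-bis(methoxymethoxy)-3-(3-methylbut-2-en-1-yl)phenol | COCOc1c(O)cc(OCOC)c(OC)c1CC=C(C)C | intermediate
8 | 5-bromobenzene-1,3-diol | Oc1cc(O)cc(Br)c1 | starting material
9 | 3-methylbut-2-enal | CC(C)=CC=O | starting material
10 | 5-bromo-3-hydroxy-2-(3-methylbut-2-en-1-ylidene)cyclohexa-3,5-dien-1-one (ortho-quinone methide) | CC(C)=CC=C1C(=O)C=C(Br)C=C1O | intermediate
11 | 7-bromo-2,2-dimethyl-2H-chromen-5-ol | CC1(C)C=Cc2c(O)cc(Br)cc2O1 | intermediate
12 | magnesium chelate of 7-bromo-5-oxido-2,2-dimethyl-2H-chromene-6-carboxylate | CC1(C)C=Cc2c3O[Mg]OC(=O)c3c(Br)cc2O1 | intermediate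
13 | 7-bromo-5-hydroxy-2,2-dimethyl-2H-chromene-6-carboxylic acid | CC1(C)C=Cc2c(O)c(C(=O)O)c(Br)cc2O1 | intermediate
14 | 5-hydroxy-7-[4-methoxy-2,5-bis(methoxymethoxy)-3-(3-methylbut-2-en-1-yl)phenoxy]-2,2-dimethyl-2H-chromene-6-carboxylic acid | CC1(C)C=Cc2c(O)c(C(=O)O)c(Oc3cc(OCOC)c(OC)c(CC=C(C)C)c3OCOC)cc2O1 | intermediate
15 | 7-[2,5-dihydroxy-4-methoxy-3-(3-methylbut-2-en-1-yl)phenoxy]-5-hydroxy-2,2-dimethyl-2H-chromene-6-carboxylic acid | CC1(C)C=Cc2c(O)c(C(=O)O)c(Oc3cc(O)c(OC)c(CC=C(C)C)c3O)cc2O1 | intermediate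
16 | O-acylisourea of acid 15 and N,N'-dicyclohexylcarbodiimide | CC1(C)C=Cc2c(O)c(C(=O)OC(=NC3CCCCC3)NC3CCCCC3)c(Oc3cc(O)c(OC)c(CC=C(C)C)c3O)cc2O1 | intermediate
17 | garcinisidone B (depsidone; ring A carries the chelated hydroxyl and the fused 2,2-dimethylpyran, ring B carries methoxy, hydroxyl and prenyl) | COc1c(O)cc2c(c1CC=C(C)C)OC(=O)c1c(cc3c(c1O)C=CC(C)(C)O3)O2 | target

## Step count and risks

Total step count: 9. Longest linear sequence: 7 steps (steps 1 to 4, then 7 to 9); the ring A branch is steps 5 and 6.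

**Step 3 (NBS bromination with the prenyl group present).** NBS may attack the trisubstituted alkene in competition with the ring. The fallback sets out from 2 and comes back at 7, putting the ring oxygen in before any alkene exists. NBS in MeCN converts 2 into 1-bromo-4-methoxy-2,5-bis(methoxymethoxy)benzene F1. Hydroxylation with Pd2(dba)3, tBuXPhos and KOH gives 4-methoxy-2,5-bis(methoxymethoxy)phenol F2. TIPSCl and imidazole give the bulky, non-directing silyl ether [4-methoxy-2,5-bis(methoxymethoxy)phenoxy]tri(propan-2-yl)silane F3. s-BuLi/TMEDA then metalates between OMOM and OMe to the silyloxy aryllithium F4, which is alkylated by 3 (CuBr·SMe2 cat.) to the prenylated silyl ether F5. TBAF in THF releases phenol 7.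

**Step 6 (carboxylation between OH and Br).** The position is hindered and deactivated by bromine, so conversion may be low; the regiochemistry of step 5 is also only supported by analogy. The fallback sets out from 8 and comes back at 13, carrying the carboxyl carbon from the start. Vilsmeier–Haack formylation of 8 (POCl3, DMF, MeCN; then water) gives 2-bromo-4,6-dihydroxybenzaldehyde F6. Chromenylation with 9 (ethylenediammonium diacetate, toluene, reflux) is now steered by the chelated ortho-hydroxy aldehyde to the carbon between the two hydroxyls and gives 7-bromo-5-hydroxy-2,2-dimethyl-2H-chromene-6-carbaldehyde F7. Pinnick oxidation (NaClO2, NaH2PO4, 2-methyl-2-butene, t-BuOH/H2O) gives 13.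

**Step 7 (Ullmann coupling with the free salicylic acid).** Decarboxylation of the electron-rich acid, self-coupling through its own phenol, or oxidation of the electron-rich phenol 7 could erode the yield. The fallback sets out from 13 and comes back at 14, coupling an ester instead of the carboxylate. MeI and KHCO3 in DMF give methyl 7-bromo-5-hydroxy-2,2-dimethyl-2H-chromene-6-carboxylate F8. Ligand-assisted coupling with 7 (CuI, picolinic acid, K3PO4, DMSO, 90 °C) gives the diaryl ether methyl ester F9. Saponification of the hindered ester (KOH, DMSO/H2O, 80 °C, Ar) gives 14.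

## Further compounds

F1 | step 3 | 1-bromo-4-methoxy-2,5-bis(methoxymethoxy)benzene | COCOc1cc(OC)c(OCOC)cc1Br
F2 | step 3 | 4-methoxy-2,5-bis(methoxymethoxy)phenol | COCOc1cc(OC)c(OCOC)cc1O
F3 | step 3 | [4-methoxy-2,5-bis(methoxymethoxy)phenoxy]tri(propan-2-yl)silane | COCOc1cc(OC)c(OCOC)cc1O[Si](C(C)C)(C(C)C)C(C)C
F4 | step 3 | [2-methoxy-3,6-bis(methoxymethoxy)-5-{[tri(propan-2-yl)silyl]oxy}phenyl]lithium | [Li]c1c(OC)c(OCOC)cc(O[Si](C(C)C)(C(C)C)C(C)C)c1OCOC
F5 | step 3 | [4-methoxy-2,5-bis(methoxymethoxy)-3-(3-methylbut-2-en-1-yl)phenoxy]tri(propan-2-yl)silane | COCOc1c(CC=C(C)C)c(OC)c(OCOC)cc1O[Si](C(C)C)(C(C)C)C(C)C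
F6 | step 6 | 2-bromo-4,6-dihydroxybenzaldehyde | O=Cc1c(O)cc(O)cc1Br
F7 | step 6 | 7-bromo-5-hydroxy-2,2-dimethyl-2H-chromene-6-carbaldehyde | CC1(C)C=Cc2c(O)c(C=O)c(Br)cc2O1
F8 | step 7 | methyl 7-bromo-5-hydroxy-2,2-dimethyl-2H-chromene-6-carboxylate | COC(=O)c1c(Br)cc2OC(C)(C)C=Cc2c1O
F9 | step 7 | methyl 5-hydroxy-7-[4-methoxy-2,5-bis(methoxymethoxy)-3-(3-methylbut-2-en-1-yl)phenoxy]-2,2-dimethyl-2H-chromene-6-carboxylate | COC(=O)c1c(Oc3cc(OCOC)c(OC)c(CC=C(C)C)c3OCOC)cc2OC(C)(C)C=Cc2c1O
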